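1. A flat curve invites a reading as equilibrium, yet it says merely that product has ceased to form, and a consumed reagent looks the same on the page.

all flasks: substrate 2.0 × 10⁻⁴ M; free catalyst 40 µM

|  | partner | temperature | remark | time |
|---|---|---|---|---|
| midnight | 0.22 mM | 0 °C | the very flask that is asked about, followed so far |  |
| winter | 0.22 mM | −15 °C | run made earlier |  |
| flask | 0.220 mM | 0 °C |  | 15 min |

| run | time / min | product / % |
|---|---|---|
| midnight | 1.50 | 22.8 |
| midnight | 3.00 | 33.7 |
| midnight | 5.00 | 40.5 |
| midnight | 6.00 | 42.1 |
| midnight | 8.00 | 41.6 |
| midnight | 10.0 | 41.7 |
| winter | 3.00 | 14.9 |
| winter | 6.00 | 28.8 |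
| winter | 10.0 | 41.1 |
| winter | 12.0 | 45.4 |
| winter | 15.0 | 51.9 |
| winter | 20.0 | 56.5 |

(standard deviation of a reading: 0.5 percentage points)

- blue: at 15 min add partner, 50.0% of the amount charged, then wait 8.0 min
- green: at 15 min raise the temperature by 10 K, then wait 8.0 min
- ochre: change nothing and wait 8.0 min more
- amber: at 15 min add free catalyst, 50.0% of the amount charged, then wait 8.0 min
- teal: at 15 min take out 90% of the product then present, then wait 8.0 min

- product that was removed still counts
- additions bring no volume worth counting

1. product, in percent of the substrate first charged, at 15 min
2. which option adds most product ("none" when 2 percentage points or less is all one gets) (blue / green / ochre / amber / teal / none)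
3. product present, with what was taken out counted in, in percent of the substrate first charged, after ochre
4. product present, with what was taken out counted in, in percent of the substrate first charged, after amber

2. The time carries little weight. The midnight readings from 6.00 min to 10.0 min stand at 42.1%, 41.6% and 41.7%, a drift that the scatter of 0.5 percentage points cannot tell from none.

3. The height of the stop carries more, since its error passes whole into the answer for 15 min. Its mean is 41.8%.

4. The nature of the stop carries the most, since the choice of option hangs on it. The winter run reaches 56.5% from the same charges, so cold sends more of them into product. The reckoning made here takes partner as the limiting reagent, with a side loss of partner that weakens in the cold. The measure is then the partner yield, 38.0%, which is the product at the stop per partner charged, both as amounts. In the winter run this yield has reached 51.4%. Added partner should then yield alike, so blue should add 21 points, while waiting, catalyst and removal add nothing.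

5. The forecast gives 41.8% now, 41.8% after ochre and 41.8% after amber, which agrees with this reckoning. It names teal as best, which differs from it: “I therefore take it as equilibrium”.

6. The flask gives 43.0% now, 43.0% after ochre and 43.0% after amber. The best option is blue, which adds 20 points, while teal adds 0 points.

    substrate + free catalyst → catalyst intermediate A (k = 160 L mol⁻¹ s⁻¹, Ea = 36.0 kJ mol⁻¹)
    catalyst intermediate B → free catalyst + product (k = 0.140 s⁻¹, Ea = 71.0 kJ mol⁻¹)
    2 free catalyst → spent catalyst (k = 170 L mol⁻¹ s⁻¹, Ea = 41.0 kJ mol⁻¹)
    partner → decomposed reagent (k = 0.00650 s⁻¹, Ea = 80.0 kJ mol⁻¹)
    partner + catalyst intermediate A → catalyst intermediate B (k = 630 L mol⁻¹ s⁻¹, Ea = 41.0 kJ mol⁻¹)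
    (constants at 0 °C)

7. Partner is the first to run out in this flask, with 0% left at 15.0 min against 48.5% of the substrate. Its decomposition to decomposed reagent is the main reason for the shortfall: the same run without that step gives 72.6% instead of 43.0%. The partner yield of 38.0% reckoned 21 points for blue, and blue adds 20 points. For the neighbouring flask with 3.7 × 10⁻⁴ M of partner, the same yield reckons 70.3%, but that flask gives 52.4%, a partner yield of 28.3%.

The numbers in the tables are simulated on assumed constants, noise included.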